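**Retrosynthetic overview**

1. Artoflavanone ⇐ its 5-O-methoxymethyl ether; the acetal is cleaved last.
2. Ring C ⇐ aryne annulation: a 5-methoxy-3-(methoxymethoxy)-4-prenylbenzyne (from an ortho-silylaryl triflate) takes up the alkoxide oxygen of an (S)-β-silyloxy Weinreb amide at C8a and its acyl carbon at C4a; ring C closes in the C4–C4a bond-forming event.
3. Enabling feature: the C5 oxygen of ring A stands directly beside aryne carbon C4a, so the C4a≡C8a bond is polarised (oxygen adds at C8a, carbanion develops at C4a), and the chain O1–C2–C3–C4 holds the amide carbonyl six atoms from that carbanion.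
4. Aryne precursor ⇐ 5-methoxyresorcinol by two directed ortho-metalations (prenyl at C6, silicon at C4a); side chain ⇐ ethyl 3,4,5-trimethoxybenzoylacetate by Noyori transfer hydrogenation, which sets C2.
5. Ring order: rings A and B are bought as benzenes; ring C is the only ring formed.

Key step: step 11

Remark: the target is the (2S) enantiomer as drawn; flavanone numbering (O1, C2, C3, C4, C4a, C5–C8, C8a) is used for the ring-A fragments as well.

**Route**

Step 1
Reactants: 1 5-methoxybenzene-1,3-diol (5-methoxyresorcinol)
Product: 2 3-methoxy-5-(methoxymethoxy)phenol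
Conditions: MOMCl (1.0 equiv), iPr2NEt, CH2Cl2, 0 °C → rt
Reagents that add atoms: chloromethyl methyl ether, COCCl
Why: O-alkylation (acetal protection) of one of two equivalent phenols with one equivalent of MOMCl should give the mono-acetal as the main part of a statistical mixture, from which diol and bis-acetal are separated and recycled.

Step 2
Reactants: 2 3-methoxy-5-(methoxymethoxy)phenol
Product: 3 triisopropyl[3-methoxy-5-(methoxymethoxy)phenoxy]silane
Conditions: TIPSCl, imidazole, DMF, rt
Reagents that add atoms: chlorotriisopropylsilane, CC(C)[Si](Cl)(C(C)C)C(C)C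
Why: Imidazole-promoted silyl ether formation caps the remaining phenol with a bulky group that neither directs lithiation nor tolerates it at the neighbouring positions.

Step 3
Reactants: 3 triisopropyl[3-methoxy-5-(methoxymethoxy)phenoxy]silane
Product: 5 triisopropyl[3-methoxy-5-(methoxymethoxy)-4-(3-methylbut-2-en-1-yl)phenoxy]silane, via aryllithium 4 (not isolated)
Conditions: n-BuLi, TMEDA, THF, −20 → 0 °C; CuI (10 mol%), prenyl bromide, −78 °C → rt
Reagents that add atoms: prenyl bromide (1-bromo-3-methylbut-2-ene), CC(C)=CCBr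
Why: Directed ortho-metalation should occur at the only position flanked by two coordinating oxygens (OMOM and OMe, future C6) because both positions next to the OTIPS group are shielded, and copper-catalysed allylic substitution at the primary carbon of prenyl bromide should give the linear prenyl arene.

Step 4
Reactants: 5 triisopropyl[3-methoxy-5-(methoxymethoxy)-4-(3-methylbut-2-en-1-yl)phenoxy]silane
Product: 6 3-methoxy-5-(methoxymethoxy)-4-(3-methylbut-2-en-1-yl)phenol
Conditions: TBAF, AcOH, THF, 0 °C
Reagents that add atoms: none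
Why: Fluoride-induced desilylation of the aryl silyl ether, buffered with acetic acid so that the phenoxide is protonated at once, should leave acetal and alkene untouched.

Step 5
Reactants: 6 3-methoxy-5-(methoxymethoxy)-4-(3-methylbut-2-en-1-yl)phenol
Product: 7 3-methoxy-5-(methoxymethoxy)-4-(3-methylbut-2-en-1-yl)phenyl isopropylcarbamate
Conditions: i-PrNCO, Et3N (cat.), CH2Cl2, rt
Reagents that add atoms: isopropyl isocyanate, CC(C)N=C=O
Why: Addition of the phenol to the isocyanate (carbamoylation) puts a strong and later mildly removable directing group on the oxygen that will become the leaving group.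

Step 6
Reactants: 7 3-methoxy-5-(methoxymethoxy)-4-(3-methylbut-2-en-1-yl)phenyl isopropylcarbamate
Product: 11 5-methoxy-3-(methoxymethoxy)-4-(3-methylbut-2-en-1-yl)-2-(trimethylsilyl)phenyl isopropylcarbamate, via N-silyl carbamate 8 (not isolated), via ortho-lithiated N-silyl carbamate 9 (not isolated), via C-silylated N-silyl carbamate 10 (not isolated)
Conditions: TBSOTf, TMEDA, Et2O, 0 °C → rt; n-BuLi, TMEDA, −78 °C; TMSCl, −78 °C → rt; aq. NH4Cl
Reagents that add atoms: chlorotrimethylsilane, C[Si](C)(C)Cl
Why: Directed ortho-metalation of the aryl carbamate after transient N-silylation should take place at the ortho position that is also flanked by the chelating OMOM group (future C4a), since the other ortho position is flanked only by a methoxy group whose methyl is pushed over it by the neighbouring prenyl group; TMSCl silylates the aryllithium and the N-silyl group is lost on aqueous work-up.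

Step 7
Reactants: 11 5-methoxy-3-(methoxymethoxy)-4-(3-methylbut-2-en-1-yl)-2-(trimethylsilyl)phenyl isopropylcarbamate
Product: 13 5-methoxy-3-(methoxymethoxy)-4-(3-methylbut-2-en-1-yl)-2-(trimethylsilyl)phenyl trifluoromethanesulfonate, via ortho-silylphenol 12 (not isolated)
Conditions: Et2NH, DBU, MeCN, 40 °C; then PhNTf2, rt
Reagents that add atoms: N-phenylbis(trifluoromethanesulfonimide), O=S(=O)(N(c1ccccc1)S(=O)(=O)C(F)(F)F)C(F)(F)F
Why: Base-induced E1cB cleavage of the N-monosubstituted carbamate (the isocyanate is trapped by diethylamine) frees the ortho-silyl phenoxide, which is sulfonylated in the same flask to give the ortho-silylaryl triflate, the standard fluoride-triggered aryne precursor.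

Step 8
Reactants: 14 ethyl 3-oxo-3-(3,4,5-trimethoxyphenyl)propanoate
Product: 15 ethyl (3S)-3-hydroxy-3-(3,4,5-trimethoxyphenyl)propanoate
Conditions: RuCl[(S,S)-TsDPEN](p-cymene) (1 mol%), HCO2H/Et3N (5:2), DMF, 40 °C
Reagents that add atoms: none
Why: Noyori asymmetric transfer hydrogenation of the aryl ketone, in which the (S,S)-TsDPEN ruthenium hydride attacks the carbonyl face fixed by the CH–π contact between the η6-arene and the aryl group (the sense that gives (S)-1-arylethanols), should set the (S)-carbinol centre that becomes C2.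

Step 9
Reactants: 15 ethyl (3S)-3-hydroxy-3-(3,4,5-trimethoxyphenyl)propanoate
Product: 16 (3S)-3-hydroxy-N-methoxy-N-methyl-3-(3,4,5-trimethoxyphenyl)propanamide
Conditions: MeNHOMe·HCl, i-PrMgCl, THF, −20 → 0 °C
Reagents that add atoms: N,O-dimethylhydroxylamine hydrochloride, CNOC.Cl
Why: Direct aminolysis of the ester by the chloromagnesium amide of N,O-dimethylhydroxylamine (Weinreb amide formation) at low temperature should proceed without retro-aldol cleavage, so the stereocentre is untouched.

Step 10
Reactants: 16 (3S)-3-hydroxy-N-methoxy-N-methyl-3-(3,4,5-trimethoxyphenyl)propanamide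
Product: 17 (3S)-N-methoxy-N-methyl-3-(3,4,5-trimethoxyphenyl)-3-[(trimethylsilyl)oxy]propanamide
Conditions: TMSCl, imidazole, CH2Cl2, 0 °C
Reagents that add atoms: chlorotrimethylsilane, C[Si](C)(C)Cl
Why: Silyl ether formation turns the secondary alcohol into a fluoride-releasable alkoxide source and removes the only acidic proton of the fragment.

Step 11
Reactants: 13 5-methoxy-3-(methoxymethoxy)-4-(3-methylbut-2-en-1-yl)-2-(trimethylsilyl)phenyl trifluoromethanesulfonate; 17 (3S)-N-methoxy-N-methyl-3-(3,4,5-trimethoxyphenyl)-3-[(trimethylsilyl)oxy]propanamide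
Product: 22 (2S)-7-methoxy-5-(methoxymethoxy)-6-(3-methylbut-2-en-1-yl)-2-(3,4,5-trimethoxyphenyl)-2,3-dihydro-4H-chromen-4-one, via cesium alkoxide 18 (not isolated), via aryne 19 (not isolated), via arylcesium 20 (not isolated), via hemiaminal alkoxide 21 (not isolated)
Conditions: CsF, 18-crown-6, THF, 0 °C → rt (13 added slowly to 17, 1.3 equiv); then 0.5 M aq. HCl, 0 °C
Reagents that add atoms: none
Why: Proposed new method: fluoride removes both trimethylsilyl groups, so aryne 19 and alkoxide 18 arise side by side with no proton source present; the alkoxide adds to the aryne carbon remote from the methoxymethoxy group (C8a), and the aryl anion 20 at C4a, held six atoms from the amide carbonyl, closes ring C by 6-exo-trig acyl addition that forms the C4–C4a bond and gives the persistent N,O-hemiaminal alkoxide 21, which releases the ketone only on the acidic quench. The closest known reaction types are the aryne annulation of salicylates to xanthones (phenoxide addition, then acyl capture by the aryl anion), the O-arylation of aliphatic alcohols with arynes and the insertion of arynes into the C–O bond of carboxylic acids; an aliphatic β-oxido amide has not been used in such an annulation. The step needs regioselectivity, which is secured by the C5 methoxymethoxy group beside the triple bond: its inductive pull and the distortion it imposes make C8a the electrophilic terminus and place the carbanion at C4a, as in 3-methoxybenzyne. No new stereocentre survives (C4 of 21 is lost on collapse), and C2 is carried over unchanged from 17 because its C–O bond is never broken and the carbonyl stays masked, so base-induced retro-oxa-Michael opening cannot occur. The absence of OH and NH protons (silyl ether as alkoxide source, Weinreb amide as acyl donor) is what should let ring closure outrun protonation of 20.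

Step 12
Reactants: 22 (2S)-7-methoxy-5-(methoxymethoxy)-6-(3-methylbut-2-en-1-yl)-2-(3,4,5-trimethoxyphenyl)-2,3-dihydro-4H-chromen-4-one
Product: 23 (2S)-5-hydroxy-7-methoxy-6-(3-methylbut-2-en-1-yl)-2-(3,4,5-trimethoxyphenyl)-2,3-dihydro-4H-chromen-4-one (artoflavanone)
Conditions: HCl (2 M in MeOH), 0 °C → rt
Reagents that add atoms: none
Why: Acid-catalysed acetal cleavage should be fast for the 5-O-acetal peri to the C4 carbonyl, because the freed phenol is hydrogen-bonded to the ketone, which also lowers its tendency to add to the prenyl double bond, and mild acid does not epimerise C2.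

**Compound list**

1 | 5-methoxybenzene-1,3-diol (5-methoxyresorcinol) | COc1cc(O)cc(O)c1 | starting material
2 | 3-methoxy-5-(methoxymethoxy)phenol | COCOc1cc(O)cc(OC)c1 | intermediate
3 | triisopropyl[3-methoxy-5-(methoxymethoxy)phenoxy]silane | COCOc1cc(OC)cc(O[Si](C(C)C)(C(C)C)C(C)C)c1 | intermediate
4 | [2-methoxy-6-(methoxymethoxy)-4-(triisopropylsilyloxy)phenyl]lithium (formed in the flask) | [Li]c1c(OCOC)cc(O[Si](C(C)C)(C(C)C)C(C)C)cc1OC | intermediate
5 | triisopropyl[3-methoxy-5-(methoxymethoxy)-4-(3-methylbut-2-en-1-yl)phenoxy]silane | CC(C)=CCc1c(OCOC)cc(O[Si](C(C)C)(C(C)C)C(C)C)cc1OC | intermediate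
6 | 3-methoxy-5-(methoxymethoxy)-4-(3-methylbut-2-en-1-yl)phenol | CC(C)=CCc1c(OCOC)cc(O)cc1OC | intermediate
7 | 3-methoxy-5-(methoxymethoxy)-4-(3-methylbut-2-en-1-yl)phenyl isopropylcarbamate | CC(C)=CCc1c(OCOC)cc(OC(=O)NC(C)C)cc1OC | intermediate
8 | N-(tert-butyldimethylsilyl) derivative of 7 (formed in the flask) | CC(C)=CCc1c(OCOC)cc(OC(=O)N(C(C)C)[Si](C)(C)C(C)(C)C)cc1OC | intermediate
9 | 8 lithiated at the ring carbon between the carbamate oxygen and OMOM (formed in the flask) | CC(C)=CCc1c(OCOC)c([Li])c(OC(=O)N(C(C)C)[Si](C)(C)C(C)(C)C)cc1OC | intermediate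
10 | N-(tert-butyldimethylsilyl) derivative of 11 (formed in the flask) | CC(C)=CCc1c(OCOC)c([Si](C)(C)C)c(OC(=O)N(C(C)C)[Si](C)(C)C(C)(C)C)cc1OC | intermediate
11 | 5-methoxy-3-(methoxymethoxy)-4-(3-methylbut-2-en-1-yl)-2-(trimethylsilyl)phenyl isopropylcarbamate | CC(C)=CCc1c(OCOC)c([Si](C)(C)C)c(OC(=O)NC(C)C)cc1OC | intermediate
12 | 5-methoxy-3-(methoxymethoxy)-4-(3-methylbut-2-en-1-yl)-2-(trimethylsilyl)phenol (formed in the flask) | CC(C)=CCc1c(OCOC)c([Si](C)(C)C)c(O)cc1OC | intermediate
13 | 5-methoxy-3-(methoxymethoxy)-4-(3-methylbut-2-en-1-yl)-2-(trimethylsilyl)phenyl trifluoromethanesulfonate | CC(C)=CCc1c(OCOC)c([Si](C)(C)C)c(OS(=O)(=O)C(F)(F)F)cc1OC | intermediate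
14 | ethyl 3-oxo-3-(3,4,5-trimethoxyphenyl)propanoate | CCOC(=O)CC(=O)c1cc(OC)c(OC)c(OC)c1 | starting material
15 | ethyl (3S)-3-hydroxy-3-(3,4,5-trimethoxyphenyl)propanoate | CCOC(=O)C[C@@H](c1cc(OC)c(OC)c(OC)c1)O | intermediate
16 | (3S)-3-hydroxy-N-methoxy-N-methyl-3-(3,4,5-trimethoxyphenyl)propanamide | CON(C)C(=O)C[C@@H](c1cc(OC)c(OC)c(OC)c1)O | intermediate
17 | (3S)-N-methoxy-N-methyl-3-(3,4,5-trimethoxyphenyl)-3-[(trimethylsilyl)oxy]propanamide | CON(C)C(=O)C[C@@H](c1cc(OC)c(OC)c(OC)c1)O[Si](C)(C)C | intermediate
18 | cesium alkoxide of 16 (formed in the flask) | CON(C)C(=O)C[C@@H](c1cc(OC)c(OC)c(OC)c1)[O-].[Cs+] | intermediate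
19 | 5-methoxy-3-(methoxymethoxy)-4-(3-methylbut-2-en-1-yl)benzyne (1,2-didehydrobenzene; formed in the flask) | COC1=CC#CC(OCOC)=C1CC=C(C)C | intermediate
20 | arylcesium from addition of 18 to 19, metal at the carbon between the new aryl ether oxygen and OMOM (formed in the flask) | CON(C)C(=O)C[C@@H](c1cc(OC)c(OC)c(OC)c1)Oc1cc(OC)c(CC=C(C)C)c(OCOC)c1[Cs] | intermediate
21 | cesium (2S)-7-methoxy-4-[methoxy(methyl)amino]-5-(methoxymethoxy)-6-(3-methylbut-2-en-1-yl)-2-(3,4,5-trimethoxyphenyl)chroman-4-olate, C4 epimers (formed in the flask) | COc1cc2c(c(OCOC)c1CC=C(C)C)C([O-])(N(C)OC)C[C@@H](c1cc(OC)c(OC)c(OC)c1)O2.[Cs+] | intermediate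
22 | (2S)-7-methoxy-5-(methoxymethoxy)-6-(3-methylbut-2-en-1-yl)-2-(3,4,5-trimethoxyphenyl)-2,3-dihydro-4H-chromen-4-one | COc1cc2c(c(OCOC)c1CC=C(C)C)C(=O)C[C@@H](c1cc(OC)c(OC)c(OC)c1)O2 | intermediate
23 | (2S)-5-hydroxy-7-methoxy-6-(3-methylbut-2-en-1-yl)-2-(3,4,5-trimethoxyphenyl)-2,3-dihydro-4H-chromen-4-one (artoflavanone) | COc1cc2c(c(O)c1CC=C(C)C)C(=O)C[C@@H](c1cc(OC)c(OC)c(OC)c1)O2 | target

**Count and risks**

Total steps: 12. Longest linear sequence: 9 (steps 1–7, 11, 12).

Steps most likely to fail:

1. Step 11 (proposed new method). The aryl anion may be protonated, or may take the C3 proton (followed by β-elimination of the aryloxide), faster than it adds to the amide carbonyl; the free alkoxide may also fragment by retro-aldol before it meets the aryne. The fallback uses known chemistry, sets out from 13 and comes back at 22. Compound 13 is heated with acetic acid and CsF in THF; insertion of aryne 19 into the C–O bond of the carboxylic acid, with the same regiochemistry (oxygen at C8a, acyl at C4a), should give the acetophenone F1. Condensation with N,N-dimethylformamide dimethyl acetal should give the enaminone F2, which closes to the chromone F3 on mild acid treatment. Palladium-catalysed asymmetric conjugate addition of 3,4,5-trimethoxyphenylboronic acid (Pd(OCOCF3)2, the t-BuPyOx enantiomer that delivers the 2S product, NH4PF6, water, 1,2-dichloroethane, 60 °C) should then give 22.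

2. Step 6. Lithiation may occur at the other ortho position of the carbamate (future C8), or the base may deprotonate the benzylic and allylic CH2 of the prenyl group instead of the ring. The fallback sets out from 1 and comes back at 12; it installs silicon while the ring is still symmetric and before the prenyl group is present. Compound 1 is converted with isopropyl isocyanate into the bis-carbamate F4. N-Silylation, ortho-lithiation and TMSCl put silicon on the only carbon flanked by two carbamates, giving the C-silyl bis-carbamate F5 with no regiochemical choice. Et2NH/DBU frees the silylresorcinol F6, and one equivalent of MOMCl gives the mono-acetal F7 (statistical, but without regioisomers). TIPSCl gives the silyl ether F8; lithiation between OMOM and OMe and copper-catalysed prenylation give the prenyl arene F9; buffered TBAF gives 12, which is triflated with PhNTf2/DBU as in step 7 to reach 13.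

3. Step 3. The allylic electrophile may be attacked at its tertiary end (1,1-dimethylallyl isomer), or the aryllithium may be lost through halogen–metal exchange and homocoupling with the ionisable prenyl bromide. The fallback sets out from 3 and comes back at 5. The aryllithium from 3 is quenched with allyl bromide (CuI cat.), where no allylic regiochemistry is at stake, to give the allyl arene F10. Olefin cross-metathesis with 2-methylbut-2-ene (second-generation Grubbs catalyst, CH2Cl2, 40 °C) then gives 5.

**Further compounds**

F1 | step 11 | 1-[2-hydroxy-4-methoxy-6-(methoxymethoxy)-5-(3-methylbut-2-en-1-yl)phenyl]ethan-1-one | CC(=O)c1c(O)cc(OC)c(CC=C(C)C)c1OCOC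
F2 | step 11 | (2E)-3-(dimethylamino)-1-[2-hydroxy-4-methoxy-6-(methoxymethoxy)-5-(3-methylbut-2-en-1-yl)phenyl]prop-2-en-1-one | CN(C)/C=C/C(=O)c1c(O)cc(OC)c(CC=C(C)C)c1OCOC
F3 | step 11 | 7-methoxy-5-(methoxymethoxy)-6-(3-methylbut-2-en-1-yl)-4H-chromen-4-one | COc1cc2occc(=O)c2c(OCOC)c1CC=C(C)C
F4 | step 6 | 5-methoxy-1,3-phenylene bis(isopropylcarbamate) | COc1cc(OC(=O)NC(C)C)cc(OC(=O)NC(C)C)c1
F5 | step 6 | 5-methoxy-2-(trimethylsilyl)-1,3-phenylene bis(isopropylcarbamate) | COc1cc(OC(=O)NC(C)C)c([Si](C)(C)C)c(OC(=O)NC(C)C)c1
F6 | step 6 | 5-methoxy-2-(trimethylsilyl)benzene-1,3-diol | COc1cc(O)c([Si](C)(C)C)c(O)c1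
F7 | step 6 | 5-methoxy-3-(methoxymethoxy)-2-(trimethylsilyl)phenol | COCOc1cc(OC)cc(O)c1[Si](C)(C)C
F8 | step 6 | triisopropyl[5-methoxy-3-(methoxymethoxy)-2-(trimethylsilyl)phenoxy]silane | COCOc1cc(OC)cc(O[Si](C(C)C)(C(C)C)C(C)C)c1[Si](C)(C)C
F9 | step 6 | triisopropyl[5-methoxy-3-(methoxymethoxy)-4-(3-methylbut-2-en-1-yl)-2-(trimethylsilyl)phenoxy]silane | COCOc1c(CC=C(C)C)c(OC)cc(O[Si](C(C)C)(C(C)C)C(C)C)c1[Si](C)(C)C
F10 | step 3 | triisopropyl[3-methoxy-5-(methoxymethoxy)-4-(prop-2-en-1-yl)phenoxy]silane | C=CCc1c(OCOC)cc(O[Si](C(C)C)(C(C)C)C(C)C)cc1OC
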